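## Structural features

The target is the C11 ether of a bicyclic sesquiterpene alcohol with O7 of umbelliferone. With ring A numbered C10–C1–C2–C3–C4–C5 and ring B C5–C6–C7–C8–C9–C10, the two cyclohexanes share the C5–C10 bond and are cis-fused, and each fusion carbon carries a methyl group (C16 on C5, C15 on C10). C4 is a gem-dimethyl carbon, so C4, C5 and C10 are three contiguous quaternary carbons; C3 beside C4 carries the acetate, C8 an exocyclic methylene (C12), and C9 the aryloxymethyl arm (C11). The stereocentres C3 (S), C5 (S), C10 (R) and C9 (S) place the acetoxy group, both angular methyl groups and C11 on one face, with C5, C10 and C9 directly adjacent. The fragile groups are the acetate and the coumarin lactone (hydride, organometallics, hydroxide) and the 1,1-disubstituted alkene, which acid can move into the ring toward C9. The real difficulty is the vicinal pair of quaternary stereocentres C5/C10 beside quaternary C4, plus the stereocentre C9 that must be built next to them. The key step uses the fact that a cis-fused decalin with oxygen at C3 beside C4Me2 and a one-carbon substituent on C8 is the [3,3] image of a 2-vinylbicyclo[2.2.2]oct-5-en-2-ol: C5 and C8 are the bridgeheads, C3–C4, C6–C7 and C9=C10 the bridges, and a new C1–C10 bond opens the cage into rings A and B.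

## Logic of the disconnections

23 to 22: the acyl–O3 bond is cut last. An acetate would not pass organolithium, hydride or potassium hydride steps. The forward step must acylate a neopentyl secondary alcohol without opening the lactone or moving the C8=C12 bond, so a neutral, nucleophile-catalysed acylation is required.

22 to 20 and 21: the C11–O bond is cut. The coumarin would not survive the reagents of the earlier steps, and the cut makes the end convergent. The forward step needs substitution at a β-branched primary carbon while the C3 hydroxyl stays untouched; the neopentyl environment of C3 should provide that discrimination.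

20 to 18 (through 19): the C9–C11 bond is cut and the alkene is moved back from C8=C12 to C8=C9 with oxygen on C12. A homoallylic alcohol beside an exocyclic methylene is the retron of a [2,3] shift of an allyl metallomethyl ether. This removes the C9 stereocentre and one carbon. The forward step must deliver the carbanion to C9 on the face of the angular methyl groups and must tolerate the C3 alkoxide.

18 to 17 to 16: the O12–CH2Sn bond and then the O12–Si bond are cut. The forward alkylation must select the primary allylic hydroxyl over the C3 hydroxyl, which is done by stoichiometry and by the hindrance at C3.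

16 to 15: the C3–H bond is cut, because a C3 ketone is what the key step delivers. The two ring A chairs of 15 are close in energy, so substrate control is not reliable. The forward step therefore needs a chiral reagent that reads the quaternary C4 against the methylene C2.

15 to 12 (through 14 and 13): the C1–C10 bond is cut and the C3–C8 bond is re-formed (retro oxy-Cope). The vicinal quaternary pair becomes a bridgehead (C5) and a methyl-bearing alkene carbon (C10) of a rigid cage, so their cis relationship needs no separate control. The forward step needs the vinyl group syn to the C9=C10 bridge and an alkoxide that keeps its charge. For the second reason O12 carries triisopropylsilyl: a smaller silyl group sits 1,3 to the alkoxide and could migrate to it, which would remove the charge acceleration.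

12 to 10 and 11: the C2–C3 bond is cut. The forward step is addition of a vinyl nucleophile to a non-enolisable ketone between two quaternary carbons, from the face of the alkene bridge.

10 to 9: no bond is cut; the enantiomers are separated. The carbonyl of 9 lies between two quaternary carbons and offers neither an enzyme nor a chiral borane a small side to read, so enantioselective reduction is not defensible here. Compound 9 is the first chiral intermediate that is a single substance, so physical resolution is placed there.

9 to 8 to 6 and 7: the C7–S bond is cut, then the C5–C6 and C7–C8 bonds (retro Diels–Alder). The cage becomes a planar, achiral dienone that already holds C4Me2, both future angular methyl groups and C12. The forward cycloaddition must form two quaternary bridgeheads, so a reactive, traceless ethylene equivalent is needed.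

6 to 4 (through 5): the two C4–CH3 bonds are cut, which leads back to an aromatic phenol. The forward step needs C- over O-methylation and needs the second methyl group to go to the methyl-bearing ortho carbon, not to the one carrying the silyloxymethyl group.

4 to 3 to 2 to 1: the O12–Si bond, the C12 oxidation level and the C8–C12 bond are removed in turn. The forward formylation must take the less hindered ortho position of 1.

## Other disconnections considered

Alternative 1: The cut is the C5–C16 bond alone. The C5 methyl group is removed, C5=C6 is conjugated to a C7 ketone, and the C3 oxygen carries a bromomethylsilyl group, giving A2. In the forward step Bu3SnH/AIBN would convert the C–Br bond of A2 into an α-silyl radical that adds 6-exo to C5, the β-carbon of the enone, to give the oxasilacycle A1. Protodesilylation would then leave the C5 methyl group and the C3 hydroxyl. In its favour, the methyl group is delivered from the C3 oxygen, so the C3–O/C16 cis relationship is fixed by the tether, and a nucleophilic radical adding to an enone is polarity-matched. On this one relationship the alternative is the better plan, because the chosen route has to set C3 with a chiral reagent. Against it, the cis ring fusion then depends on a C3/C10 relationship that must already exist in A2. The key step makes one C–C bond and no permanent ring. From A1 the C7 oxygen must be removed, C12 added at C8 and C11 added at C9 with control beside quaternary C10. Both key steps are intramolecular and geometrically constrained and are equal in that respect. Structurally the chosen shift creates ring A and the C5/C10 pair at once, and in step economy the alternative would be clearly longer.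

Alternative 2: The cut is the C5–C10 bond. Ring A is opened to the six-membered lactone A4 (O–C6–C5–C4–C3–C2) carrying an (E)-alkenyl group on C2; A4 would be built from (R)-pantolactone A5, which supplies C3 and C4. In the forward step the silyl ketene acetal of A4 would rearrange [3,3] through the boat shape imposed by the lactone ring. This forms C5–C10, breaks C2–O and gives the cyclohexene acid A3. In its favour, the absolute configuration comes from A5 without any resolution, and on this point the alternative is better than the chosen plan. The C3 oxygen and the gem-dimethyl group are present from the start, and the (E)-alkene with the boat geometry should translate into cis methyl groups. Against it, the new bond must join two fully substituted carbons with quaternary C4 next door, and nothing comparable to cage strain drives it. The lactone has to be enolised at a very hindered α-carbon. After A3, ring B is still missing: C7 and C11 must be added, C9 set, and the C1=C2 bond reduced. Both plans use a suprafacial [3,3] shift and are equal in the reliability of chirality transfer. The chosen plan has the stronger driving force and the shorter path to ring B, so the alternative would need more steps.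

Alternative 3: Two bonds are cut, C9–C10 and C5–C16 (the latter as a 1,2-shift), which leads to the monocyclic tertiary alcohol A7 with a tethered allylsilane. In the forward step a Lewis acid such as SnCl4 would ionise the C5 alcohol of A7. A methyl group would move from C10 to C5, and the C10 cation would be captured by C9 of the allylsilane, closing ring B and releasing the C8 methylene to give A6. In its favour, the whole carbon skeleton, both protected oxygens and the exocyclic alkene would appear in one step from a monocyclic precursor; in step economy and convergence the alternative is the better plan. Against it, C5, C10 and C9 would all be formed from planar cations with only the C3 silyloxy group as a controlling element. A methyl shift from C4 instead of C10, direct five-membered capture of the C5 cation by the alkene, and proton loss are all open. Mechanistically the chosen route is concerted and cage-controlled where the alternative is stepwise and cationic, so the chosen route is longer but has a named control element for every stereocentre.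

Key step: step 9

## Remarks on the chemistry

- Locants C1–C16 in the arguments are the terpenoid locants defined under "Structural features"; compound names use systematic locants.
- Compounds 8 and 9 are racemic (the bridgehead relationship is fixed by the cage); from 10 onward every compound is a single enantiomer.
- The elution order of the enantiomers of 9 cannot be foreseen; 10 is to be identified by the sign of the n→π* Cotton effect of its β,γ-unsaturated ketone and confirmed by anomalous-dispersion X-ray analysis of a crystalline later intermediate.
- The stereodescriptors of 12 and 15 were checked against 23: C5 is carried unchanged, and suprafacial bond formation gives the C10 configuration of the target.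

## Route

Step 1
Reactants: 1 3,4-dimethylphenol
Product: 2 2-hydroxy-4,5-dimethylbenzaldehyde
Conditions: MgCl2, Et3N, (CH2O)n, MeCN, reflux; then 1 M HCl
Reagents that add atoms: paraformaldehyde (reacts as formaldehyde), C=O
Why: Magnesium phenoxide-directed ortho-formylation (hydroxymethylation, then hydride transfer to a second formaldehyde); the ortho position between OH and the ring methyl group is shielded, so the other ortho carbon (future C8) should react.

Step 2
Reactants: 2 2-hydroxy-4,5-dimethylbenzaldehyde
Product: 3 2-(hydroxymethyl)-4,5-dimethylphenol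
Conditions: NaBH4, MeOH, 0 °C
Reagents that add atoms: none
Why: Borohydride reduction of an aryl aldehyde; the cold, neutral work-up avoids loss of water from the salicyl alcohol.

Step 3
Reactants: 3 2-(hydroxymethyl)-4,5-dimethylphenol
Product: 4 4,5-dimethyl-2-{[tri(propan-2-yl)silyl]oxymethyl}phenol
Conditions: TIPSCl, imidazole, DMF, 0 °C
Reagents that add atoms: chlorotri(propan-2-yl)silane, CC(C)[Si](Cl)(C(C)C)C(C)C
Why: Imidazole-mediated silylation; the primary aliphatic hydroxyl should react ahead of the hydrogen-bonded phenol with the bulky chlorosilane, and any aryl silyl ether formed is the more labile one on mild basic work-up.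

Step 4
Reactants: 4 4,5-dimethyl-2-{[tri(propan-2-yl)silyl]oxymethyl}phenol
Product: 6 4,5,6,6-tetramethyl-2-{[tri(propan-2-yl)silyl]oxymethyl}cyclohexa-2,4-dien-1-one, via ortho-methylated phenol 5 (not isolated)
Conditions: NaH, MeI, toluene, 0 → 60 °C, dark
Reagents that add atoms: iodomethane, CI
Why: Alkylative dearomatisation of a phenoxide; the tight sodium phenoxide ion pair in toluene directs methyl to the ortho carbon, first to the free ortho C–H (giving 5 after tautomerisation), then to the same carbon again because the other ortho carbon carries the bulky silyloxymethyl group. The product cannot re-aromatise.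

Step 5
Reactants: 6 4,5,6,6-tetramethyl-2-{[tri(propan-2-yl)silyl]oxymethyl}cyclohexa-2,4-dien-1-one; 7 phenyl vinyl sulfone
Product: 8 rac-7-(benzenesulfonyl)-3,3,4,5-tetramethyl-1-{[tri(propan-2-yl)silyl]oxymethyl}bicyclo[2.2.2]oct-5-en-2-one (both C7 epimers, possibly with the 8-sulfonyl regioisomers; all converge in step 6)
Conditions: toluene, BHT (cat.), 130 °C, sealed tube
Reagents that add atoms: none
Why: Diels–Alder reaction of a 2,4-cyclohexadienone, locked s-cis, with an activated ethylene equivalent; it forms the C5–C6 and C7–C8 bonds and both quaternary bridgeheads. Regio- and endo/exo-selectivity do not matter because the sulfonyl group is removed.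

Step 6
Reactants: 8 rac-7-(benzenesulfonyl)-3,3,4,5-tetramethyl-1-{[tri(propan-2-yl)silyl]oxymethyl}bicyclo[2.2.2]oct-5-en-2-one
Product: 9 rac-3,3,4,5-tetramethyl-1-{[tri(propan-2-yl)silyl]oxymethyl}bicyclo[2.2.2]oct-5-en-2-one
Conditions: 6% Na(Hg), Na2HPO4, MeOH–THF, −20 °C
Reagents that add atoms: none
Why: Reductive desulfonylation by electron transfer to the aryl sulfone; the ketone is non-enolisable and unconjugated and should survive the buffered, cold conditions.

Step 7
Reactants: 9 rac-3,3,4,5-tetramethyl-1-{[tri(propan-2-yl)silyl]oxymethyl}bicyclo[2.2.2]oct-5-en-2-one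
Product: 10 (1R,4S)-3,3,4,5-tetramethyl-1-{[tri(propan-2-yl)silyl]oxymethyl}bicyclo[2.2.2]oct-5-en-2-one
Conditions: preparative SFC, amylose tris(3,5-dimethylphenylcarbamate) phase, CO2/i-PrOH
Reagents that add atoms: none
Why: Chromatographic resolution of a racemate on a chiral stationary phase; no bond is made or broken. The carbonyl lies between two quaternary carbons, so a reagent-based resolution by reduction is not defensible, and the mirror-image ketone is set aside.

Step 8
Reactants: 10 (1R,4S)-3,3,4,5-tetramethyl-1-{[tri(propan-2-yl)silyl]oxymethyl}bicyclo[2.2.2]oct-5-en-2-one; 11 vinylmagnesium bromide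
Product: 12 (1R,2S,4S)-2-ethenyl-3,3,4,5-tetramethyl-1-{[tri(propan-2-yl)silyl]oxymethyl}bicyclo[2.2.2]oct-5-en-2-ol
Conditions: CeCl3 (anhydrous), 11, THF, −78 °C; then 10, −78 → 0 °C; aq. NH4Cl
Reagents that add atoms: none
Why: Organocerium 1,2-addition to a hindered, non-enolisable ketone. The gem-dimethyl group shields both faces equally, so the choice is made by the bridges: approach past the sp2 C9–H is easier than past the C7 methylene hydrogens, which places the vinyl group syn to the C9=C10 bridge and the hydroxyl anti to it.

Step 9
Reactants: 12 (1R,2S,4S)-2-ethenyl-3,3,4,5-tetramethyl-1-{[tri(propan-2-yl)silyl]oxymethyl}bicyclo[2.2.2]oct-5-en-2-ol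
Product: 15 (4aR,8aS)-1,1,4a,8a-tetramethyl-6-{[tri(propan-2-yl)silyl]oxymethyl}-3,4,4a,7,8,8a-hexahydronaphthalen-2(1H)-one, via potassium alkoxide 13 (not isolated), via potassium enolate 14 (not isolated)
Conditions: KH, 18-crown-6, THF, 0 → 66 °C; then aq. NH4Cl, 0 °C
Reagents that add atoms: none
Why: KH with 18-crown-6 gives the dissociated alkoxide 13, whose vinyl group lies over the C9=C10 bridge; a concerted [3,3] shift through the boat-shaped six-carbon array held by the cage joins C1 to C10 while the C3–C8 cage bond breaks, and the enolate 14 is protonated at C2 on work-up. The closest known reaction type is the anionic oxy-Cope rearrangement of 2-vinylbicyclo[2.2.2]oct-5-en-2-ols to cis-fused octalones, from which this case differs only in the methyl group on the bond-forming alkene carbon. Ring A (C10–C1–C2–C3–C4–C5) is closed by sigmatropic bond formation between two sp2 termini pre-positioned by the cage, not by a polar cyclisation; ring B is the former cyclohexene of the cage. The only new stereocentre, C10, is set by the cage: C1 can reach C10 only on the face turned toward the C3–C4 bridge, so the C10 methyl group ends cis to the C5 methyl group, a direct relay from the C5 bridgehead. The step needs [3,3] selectivity over a [1,3] shift and over heterolysis of the C3–C8 bond; the syn vinyl/alkene arrangement from step 8, the release of cage strain and the irreversible formation of the enolate should secure it. The triisopropylsilyl ether is too bulky to migrate to the tertiary alkoxide, so the negative charge that accelerates the shift is kept. Protonation at C2 creates no stereocentre, and C5 and C10 bear no hydrogen that base could remove.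

Step 10
Reactants: 15 (4aR,8aS)-1,1,4a,8a-tetramethyl-6-{[tri(propan-2-yl)silyl]oxymethyl}-3,4,4a,7,8,8a-hexahydronaphthalen-2(1H)-one
Product: 16 (2S,4aR,8aS)-1,1,4a,8a-tetramethyl-6-{[tri(propan-2-yl)silyl]oxymethyl}-1,2,3,4,4a,7,8,8a-octahydronaphthalen-2-ol
Conditions: (R)-Me-CBS oxazaborolidine, catecholborane, toluene, −78 → −40 °C; then MeOH, aq. NaOH
Reagents that add atoms: none
Why: Corey–Bakshi–Shibata reduction; the catalyst distinguishes the quaternary C4 (large) from the C2 methylene (small), and the (R)-catalyst delivers hydride to the face opposite the angular methyl groups, giving the (S)-carbinol with the hydroxyl cis to them. Reagent control is chosen because the two ring A chairs of 15 are close in energy; catecholborane at low temperature should leave the trisubstituted alkene untouched.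

Step 11
Reactants: 16 (2S,4aR,8aS)-1,1,4a,8a-tetramethyl-6-{[tri(propan-2-yl)silyl]oxymethyl}-1,2,3,4,4a,7,8,8a-octahydronaphthalen-2-ol
Product: 17 (2S,4aR,8aS)-6-(hydroxymethyl)-1,1,4a,8a-tetramethyl-1,2,3,4,4a,7,8,8a-octahydronaphthalen-2-ol
Conditions: TBAF, THF, 0 °C → rt
Reagents that add atoms: none
Why: Fluoride-induced cleavage of the silyl ether; no other group responds to fluoride.

Step 12
Reactants: 17 (2S,4aR,8aS)-6-(hydroxymethyl)-1,1,4a,8a-tetramethyl-1,2,3,4,4a,7,8,8a-octahydronaphthalen-2-ol
Product: 18 (2S,4aR,8aS)-1,1,4a,8a-tetramethyl-6-{[(tributylstannyl)methoxy]methyl}-1,2,3,4,4a,7,8,8a-octahydronaphthalen-2-ol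
Conditions: KH (1.05 equiv), THF, 0 °C; Bu3SnCH2I (1.1 equiv), 0 °C → rt
Reagents that add atoms: tributyl(iodomethyl)stannane, CCCC[Sn](CCCC)(CCCC)CI
Why: Williamson etherification with one equivalent of base; the primary allylic alkoxide is the more acidic and far less hindered site, and the neopentyl C3 alkoxide beside C4Me2 should not compete for the sluggish electrophile.

Step 13
Reactants: 18 (2S,4aR,8aS)-1,1,4a,8a-tetramethyl-6-{[(tributylstannyl)methoxy]methyl}-1,2,3,4,4a,7,8,8a-octahydronaphthalen-2-ol
Product: 20 (2S,4aR,5S,8aS)-5-(hydroxymethyl)-1,1,4a,8a-tetramethyl-6-methylidenedecahydronaphthalen-2-ol, via dilithiated ether 19 (not isolated)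
Conditions: n-BuLi (2.5 equiv), THF, −78 → −50 °C; then H2O
Reagents that add atoms: none
Why: Still–Wittig [2,3]-sigmatropic rearrangement: the first equivalent of n-BuLi forms the C3 lithium alkoxide, the second exchanges tin for lithium, and the α-alkoxy carbanion of 19 attacks C9 through a five-membered envelope while the double bond moves to C8=C12. C9 should be set by attack on the convex face, syn to the angular methyl groups, because the other face is covered by ring A (C1 or the C4 gem-dimethyl carbon, depending on the half-chair of ring B); the equatorial 3-alkoxide favours the half-chair in which only the C5 methyl group flanks the attacked face.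

Step 14
Reactants: 20 (2S,4aR,5S,8aS)-5-(hydroxymethyl)-1,1,4a,8a-tetramethyl-6-methylidenedecahydronaphthalen-2-ol; 21 umbelliferone (7-hydroxy-2H-chromen-2-one)
Product: 22 7-{[(1S,4aS,6S,8aR)-6-hydroxy-4a,5,5,8a-tetramethyl-2-methylidenedecahydronaphthalen-1-yl]methoxy}-2H-chromen-2-one
Conditions: PPh3, DIAD, THF, 0 °C → rt
Reagents that add atoms: none
Why: Mitsunobu etherification; the acidic phenol is a competent pronucleophile, only the primary C11 hydroxyl forms a reactive alkoxyphosphonium ion, and the neopentyl secondary C3 hydroxyl stays inert. Substitution at C11 does not touch C9.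

Step 15
Reactants: 22 7-{[(1S,4aS,6S,8aR)-6-hydroxy-4a,5,5,8a-tetramethyl-2-methylidenedecahydronaphthalen-1-yl]methoxy}-2H-chromen-2-one
Product: 23 (2S,4aR,5S,8aS)-1,1,4a,8a-tetramethyl-6-methylidene-5-{[(2-oxo-2H-chromen-7-yl)oxy]methyl}decahydronaphthalen-2-yl acetate
Conditions: Ac2O, DMAP, pyridine, CH2Cl2, rt
Reagents that add atoms: acetic anhydride, CC(=O)OC(C)=O
Why: DMAP-catalysed acylation of a hindered secondary alcohol; the conditions are non-acidic, so the exocyclic alkene should stay in place, and they do not open the coumarin lactone.

## Compound list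

1 | 3,4-dimethylphenol | Cc1ccc(O)cc1C | starting material
2 | 2-hydroxy-4,5-dimethylbenzaldehyde | Cc1cc(C=O)c(O)cc1C | intermediate
3 | 2-(hydroxymethyl)-4,5-dimethylphenol | Cc1cc(CO)c(O)cc1C | intermediate
4 | 4,5-dimethyl-2-{[tri(propan-2-yl)silyl]oxymethyl}phenol | Cc1cc(CO[Si](C(C)C)(C(C)C)C(C)C)c(O)cc1C | intermediate
5 | 2,3,4-trimethyl-6-{[tri(propan-2-yl)silyl]oxymethyl}phenol | Cc1cc(CO[Si](C(C)C)(C(C)C)C(C)C)c(O)c(C)c1C | intermediate (not isolated)
6 | 4,5,6,6-tetramethyl-2-{[tri(propan-2-yl)silyl]oxymethyl}cyclohexa-2,4-dien-1-one (achiral) | CC1=C(C)C(C)(C)C(=O)C(CO[Si](C(C)C)(C(C)C)C(C)C)=C1 | intermediate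
7 | phenyl vinyl sulfone | C=CS(=O)(=O)c1ccccc1 | starting material
8 | rac-7-(benzenesulfonyl)-3,3,4,5-tetramethyl-1-{[tri(propan-2-yl)silyl]oxymethyl}bicyclo[2.2.2]oct-5-en-2-one, racemic, both C7 epimers, bridgehead relationship fixed by the cage | O=C1C(C)(C)C2(C)CC(S(=O)(=O)c3ccccc3)C1(CO[Si](C(C)C)(C(C)C)C(C)C)C=C2C | intermediate
9 | rac-3,3,4,5-tetramethyl-1-{[tri(propan-2-yl)silyl]oxymethyl}bicyclo[2.2.2]oct-5-en-2-one, racemate of 10 | O=C1C(C)(C)C2(C)CCC1(CO[Si](C(C)C)(C(C)C)C(C)C)C=C2C | intermediate
10 | (1R,4S)-3,3,4,5-tetramethyl-1-{[tri(propan-2-yl)silyl]oxymethyl}bicyclo[2.2.2]oct-5-en-2-one | O=C1C(C)(C)[C@@]2(C)CC[C@]1(CO[Si](C(C)C)(C(C)C)C(C)C)C=C2C | intermediate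
11 | vinylmagnesium bromide | C=C[Mg]Br | starting material
12 | (1R,2S,4S)-2-ethenyl-3,3,4,5-tetramethyl-1-{[tri(propan-2-yl)silyl]oxymethyl}bicyclo[2.2.2]oct-5-en-2-ol (vinyl syn to the alkene bridge) | C=C[C@]1(O)C(C)(C)[C@@]2(C)CC[C@]1(CO[Si](C(C)C)(C(C)C)C(C)C)C=C2C | intermediate
13 | potassium alkoxide of 12 | C=C[C@]1([O-])C(C)(C)[C@@]2(C)CC[C@]1(CO[Si](C(C)C)(C(C)C)C(C)C)C=C2C.[K+] | intermediate (not isolated)
14 | potassium C2=C3 enolate of 15 | CC(C)[Si](C(C)C)(C(C)C)OCC1=C[C@@]2(C)CC=C([O-])C(C)(C)[C@@]2(C)CC1.[K+] | intermediate (not isolated)
15 | (4aR,8aS)-1,1,4a,8a-tetramethyl-6-{[tri(propan-2-yl)silyl]oxymethyl}-3,4,4a,7,8,8a-hexahydronaphthalen-2(1H)-one (cis-fused, methyl groups cis) | CC(C)[Si](C(C)C)(C(C)C)OCC1=C[C@@]2(C)CCC(=O)C(C)(C)[C@@]2(C)CC1 | intermediate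
16 | (2S,4aR,8aS)-1,1,4a,8a-tetramethyl-6-{[tri(propan-2-yl)silyl]oxymethyl}-1,2,3,4,4a,7,8,8a-octahydronaphthalen-2-ol (hydroxyl cis to the angular methyl groups) | CC(C)[Si](C(C)C)(C(C)C)OCC1=C[C@@]2(C)CC[C@H](O)C(C)(C)[C@@]2(C)CC1 | intermediate
17 | (2S,4aR,8aS)-6-(hydroxymethyl)-1,1,4a,8a-tetramethyl-1,2,3,4,4a,7,8,8a-octahydronaphthalen-2-ol | OCC1=C[C@@]2(C)CC[C@H](O)C(C)(C)[C@@]2(C)CC1 | intermediate
18 | (2S,4aR,8aS)-1,1,4a,8a-tetramethyl-6-{[(tributylstannyl)methoxy]methyl}-1,2,3,4,4a,7,8,8a-octahydronaphthalen-2-ol | CCCC[Sn](CCCC)(CCCC)COCC1=C[C@@]2(C)CC[C@H](O)C(C)(C)[C@@]2(C)CC1 | intermediate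
19 | dilithio derivative of 18 (lithium alkoxide at O3, lithium in place of tin) | [Li]COCC1=C[C@@]2(C)CC[C@H](O[Li])C(C)(C)[C@@]2(C)CC1 | intermediate (not isolated)
20 | (2S,4aR,5S,8aS)-5-(hydroxymethyl)-1,1,4a,8a-tetramethyl-6-methylidenedecahydronaphthalen-2-ol | C=C1CC[C@]2(C)C(C)(C)[C@@H](O)CC[C@]2(C)[C@H]1CO | intermediate
21 | umbelliferone (7-hydroxy-2H-chromen-2-one) | O=c1ccc2ccc(O)cc2o1 | starting material
22 | 7-{[(1S,4aS,6S,8aR)-6-hydroxy-4a,5,5,8a-tetramethyl-2-methylidenedecahydronaphthalen-1-yl]methoxy}-2H-chromen-2-one | C=C1CC[C@]2(C)C(C)(C)[C@@H](O)CC[C@]2(C)[C@H]1COc1ccc2ccc(=O)oc2c1 | intermediate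
23 | (2S,4aR,5S,8aS)-1,1,4a,8a-tetramethyl-6-methylidene-5-{[(2-oxo-2H-chromen-7-yl)oxy]methyl}decahydronaphthalen-2-yl acetate | C=C1CC[C@]2(C)C(C)(C)[C@@H](OC(C)=O)CC[C@]2(C)[C@H]1COc1ccc2ccc(=O)oc2c1 | target

## Step count and least certain steps

Total step count: 15. Longest linear sequence: 15 steps (1 to 23); 7, 11 and 21 are bought.

Step 9 (key step). The [3,3] shift has to create quaternary C10 beside quaternary C5. Bond formation at the methyl-bearing alkene carbon may be slow enough that heterolysis of the C3–C8 bond, followed by recombination to a [1,3]-shift product, or simple fragmentation of the alkoxide takes over. Fallback without an alkoxide: from 12, silylation (TMSOTf, 2,6-lutidine) would give the trimethylsilyl ether F1. A neutral thermal oxy-Cope rearrangement of F1 (decalin, about 230 °C, sealed, base-washed glass) would give the trimethylsilyl enol ether F2, and mild hydrolysis (K2CO3, MeOH) would return to the route at 15.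

Step 4. Methyl transfer to the phenoxide oxygen, and to the ortho carbon that carries the silyloxymethyl group, may compete with the two C-methylations at the other ortho carbon and leave little dienone. Fallback with bromine as a blocking group that is exchanged for C12 after dearomatisation: from 1, ortho-bromination (NBS, MeCN, 0 °C) would give 2-bromo-4,5-dimethylphenol F3. The same NaH/MeI/toluene treatment can then alkylate only the free ortho carbon and would give 2-bromo-4,5,6,6-tetramethylcyclohexa-2,4-dien-1-one F4. Stille coupling of F4 with (tributylstannyl)methanol (Pd(PPh3)4, dioxane, 80 °C) would give 2-(hydroxymethyl)-4,5,6,6-tetramethylcyclohexa-2,4-dien-1-one F5, and silylation (TIPSCl, imidazole) would return to the route at 6.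

Step 5. The cycloaddition has to bond both fully substituted diene termini; it may be so slow that dimerisation or decomposition of the dienone and polymerisation of the sulfone win. Fallback with a more reactive two-carbon partner and a later adjustment of the oxidation level: from 6, (E)-1,2-bis(phenylsulfonyl)ethene (toluene, 90 °C) would give the bis-sulfone cycloadduct F6. Reductive elimination (Na(Hg), NaH2PO4, MeOH, −20 °C) would give the bicyclo[2.2.2]octa-5,7-dien-2-one F7, which is kept cold because such dienones can lose a ketene on heating. Diimide (potassium azodicarboxylate, AcOH, MeOH, 0 °C) would reduce only the disubstituted double bond and return to the route at 9.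

Step 13. The carbanion has to reach a neopentyl terminus. The [2,3] shift may be slow enough that a [1,2] shift or protonation intervenes, and delivery to the concave face may erode the selectivity at C9. Fallback by a charge-free [3,3] route with one-carbon degradation: from 17, Johnson–Claisen rearrangement (MeC(OEt)3, cat. propionic acid, 140 °C) would give the ethyl ester F8, and saponification (LiOH, THF/H2O) the acid F9. Barton decarboxylative hydroxylation through the N-acyloxypyridine-2-thione F10 (DCC, N-hydroxypyridine-2-thione; hν, O2, t-BuSH; then P(OMe)3) would return to the route at 20.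

Step 14. Substitution at the β-branched C11 may be slow, so that the alkoxyphosphonium ion is diverted into elimination toward a C9=C11 diene or into alkylation of the hydrazide. Fallback that forms the aryl–oxygen bond instead of the alkyl–oxygen bond: from 20, palladium-catalysed C–O coupling with commercial 7-bromo-2H-chromen-2-one (O=c1ccc2ccc(Br)cc2o1; Pd2(dba)3 as the zerovalent palladium source, t-BuBrettPhos, Cs2CO3, toluene, 90 °C) would engage only the primary hydroxyl and return to the route directly at 22.

## Further compounds

F1 | step 9 | trimethylsilyl ether of 12, (1R,2S,4S)-2-ethenyl-3,3,4,5-tetramethyl-1-{[tri(propan-2-yl)silyl]oxymethyl}-2-(trimethylsilyloxy)bicyclo[2.2.2]oct-5-ene | C=C[C@]1(O[Si](C)(C)C)C(C)(C)[C@@]2(C)CC[C@]1(CO[Si](C(C)C)(C(C)C)C(C)C)C=C2C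
F2 | step 9 | trimethylsilyl enol ether (C2=C3) of 15 | CC(C)[Si](C(C)C)(C(C)C)OCC1=C[C@@]2(C)CC=C(O[Si](C)(C)C)C(C)(C)[C@@]2(C)CC1
F3 | step 4 | 2-bromo-4,5-dimethylphenol | Cc1cc(Br)c(O)cc1C
F4 | step 4 | 2-bromo-4,5,6,6-tetramethylcyclohexa-2,4-dien-1-one | CC1=C(C)C(C)(C)C(=O)C(Br)=C1
F5 | step 4 | 2-(hydroxymethyl)-4,5,6,6-tetramethylcyclohexa-2,4-dien-1-one | CC1=C(C)C(C)(C)C(=O)C(CO)=C1
F6 | step 5 | rac-7,8-bis(benzenesulfonyl)-3,3,4,5-tetramethyl-1-{[tri(propan-2-yl)silyl]oxymethyl}bicyclo[2.2.2]oct-5-en-2-one (trans-disulfone, racemic) | O=C1C(C)(C)C2(C)C(S(=O)(=O)c3ccccc3)C(S(=O)(=O)c3ccccc3)C1(CO[Si](C(C)C)(C(C)C)C(C)C)C=C2C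
F7 | step 5 | rac-3,3,4,5-tetramethyl-1-{[tri(propan-2-yl)silyl]oxymethyl}bicyclo[2.2.2]octa-5,7-dien-2-one | O=C1C(C)(C)C2(C)C=CC1(CO[Si](C(C)C)(C(C)C)C(C)C)C=C2C
F8 | step 13 | ethyl [(1S,4aS,6S,8aR)-6-hydroxy-4a,5,5,8a-tetramethyl-2-methylidenedecahydronaphthalen-1-yl]acetate | C=C1CC[C@]2(C)C(C)(C)[C@@H](O)CC[C@]2(C)[C@H]1CC(=O)OCC
F9 | step 13 | [(1S,4aS,6S,8aR)-6-hydroxy-4a,5,5,8a-tetramethyl-2-methylidenedecahydronaphthalen-1-yl]acetic acid | C=C1CC[C@]2(C)C(C)(C)[C@@H](O)CC[C@]2(C)[C@H]1CC(=O)O
F10 | step 13 | N-acyloxypyridine-2-thione (Barton ester) of F9 | C=C1CC[C@]2(C)C(C)(C)[C@@H](O)CC[C@]2(C)[C@H]1CC(=O)On1ccccc1=S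
F0 | step 14 | none | none
A1 | alternative 1 | oxasilacycle C3–O–SiMe2–C16H2–C5 on the cis-fused 7-keto decalin with C9 dioxolane | C[Si]1(C)C[C@@]25CC(=O)CC3(OCCO3)[C@@]5(C)CC[C@H](O1)C2(C)C
A2 | alternative 1 | (bromomethyl)dimethylsilyl ether of the C3 alcohol on the C5=C6 7-enone with C9 dioxolane, C3–O cis to the C10 methyl group | BrC[Si](C)(C)O[C@H]1CC[C@@]2(C)C(=CC(=O)CC23OCCO3)C1(C)C
A3 | alternative 2 | ring A cyclohexene carboxylic acid with quaternary C5 and C10, C3 benzyl ether and the dioxolane-masked acetonyl arm | OC(=O)[C@]1(C)C(C)(C)[C@@H](OCc2ccccc2)C=C[C@]1(C)CC3(C)OCCO3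
A4 | alternative 2 | six-membered lactone O–C6–C5–C4–C3–C2 with C3 benzyl ether and the (E)-alkenyl group on C2, C2/C3 cis, C5 epimers | O=C1O[C@H](/C=C(\C)CC2(C)OCCO2)[C@H](OCc2ccccc2)C(C)(C)C1C
A5 | alternative 2 | (R)-pantolactone | CC1(C)COC(=O)[C@@H]1O
A6 | alternative 3 | complete decalin core as C3 tert-butyldimethylsilyl and C11 tert-butyldiphenylsilyl ether | C=C1CC[C@]2(C)C(C)(C)[C@@H](O[Si](C)(C)C(C)(C)C)CC[C@]2(C)[C@H]1CO[Si](c1ccccc1)(c1ccccc1)C(C)(C)C
A7 | alternative 3 | tertiary C5 alcohol of the 4,4,10,10-tetramethylcyclohexane with C3 silyl ether and the (Z)-allylsilane side chain (C5 epimers) | C[Si](C)(C)C/C(CCC1(O)C(C)(C)[C@@H](O[Si](C)(C)C(C)(C)C)CCC1(C)C)=C\CO[Si](c1ccccc1)(c1ccccc1)C(C)(C)C
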